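## The problem

5,8-Dihydroxy-3,7,2',3',4'-pentamethoxyflavone (16) is a 2-aryl-4H-chromen-4-one. Benzo ring A and pyranone ring C are fused at C4a–C8a, and ring B (2,3,4-trimethoxyphenyl) is attached to C2 by a single bond. The molecule has no stereocentre; the only stereochemical element on the way is the geometry of a tetrasubstituted enol ether, and the one racemic centre that appears in an intermediate is erased in the following step. The task is therefore regiochemical. Ring A carries oxygen at C5, C7, C8 and C8a and ring C at C3; five oxygens are methyl ethers and two (C5, C8) are free, so a global demethylation is excluded and the two hydroxyls must be told apart from the methoxy groups by the way they are introduced. The 5,8-hydroquinone is oxidised by air, fastest in base, and the chromone is opened at C2 by hot alkali. The 3- and 5-oxygens next to the C4 carbonyl are the ones a chelating Lewis acid cleaves first, so the hydroquinone should appear last, under reducing and near-neutral conditions. Ring B is electron-rich and ortho-substituted, which makes its carbonyl derivatives slow electrophiles. The enabling feature is that C4a is ortho to O1 and para to the 7-OMe while the other ortho position of O1, C8, already bears oxygen, so an acylium ion at C4 tethered through O1–C2=C3 has only C4a to attack.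

## Retrosynthesis

**C5–O.** The C5 hydroxyl of 16 is removed first. Quinone 15 gives 16 by reduction, and 15 comes from the 8-hydroxyflavone 14 by oxidation at the free position para to the phenol. This cut is preferred to carrying a protected C5 oxygen through the synthesis because it makes ring A one oxygen simpler and because the two free hydroxyls of 16 then arise from one phenol and its para position, never from selective ether cleavage. The forward reaction must oxidise only C5; C7 (OMe) and C8a (ring fusion) block both ortho positions.

**O8 protecting group.** Phenol 14 is masked as benzyl ether 13. Benzyl is removable by hydrogenolysis without touching methyl ethers or the chromone, and it blocks one ortho position of the ring A oxygen during ring closure.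

**C4–C4a (key cut).** Opening ring C of 13 at C4–C4a gives the β-aryloxyacrylic acid 11, activated in the forward direction as acyl chloride 12. The neighbouring cut at O1–C2 (cyclodehydration of an o-hydroxyaryl 1,3-diketone) would need an o-hydroxyaryl methoxymethyl ketone with the full ring A pattern, several steps from commercial material. The C4–C4a cut reduces ring A to a simple phenol. Acid 11 is acyclic and already holds every carbon and all seven oxygens of 13. The forward reaction must acylate C4a only and leave the benzyl and vinyl ethers intact.

**O1–C2.** Acid 11 is the saponification product of ester 10, which is cut at the aryl vinyl ether oxygen into phenol 4 and enol triflate 9. Conjugate addition of 4 to an arylpropiolate would be the classical alternative, but it leaves C3 unsubstituted and postpones the 3-OMe to a late oxidation. The enol triflate carries the 3-OMe from the start. The forward reaction is a C–O bond formation at a hindered, tetrasubstituted vinyl carbon. Palladium catalysis is chosen over plain phenoxide substitution because a bare phenoxide may attack the sulfur of the triflate.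

**C2–C3.** Triflate 9 comes from β-keto ester 8, which is cut between the ketone carbon (future C2) and the α-carbon (future C3) into aroyl chloride 7, made from acid 5, and the enolate of methyl methoxyacetate 6. Ester 6 supplies C3, C4 and the 3-OMe in one commercial piece. The forward reaction must be a clean C-acylation, and the triflation should be chelation-controlled so that OTf lies cis to the ester.

**Phenol 4.** The C–O bond of 4 at the future O1 is traced to a C–C bond by Baeyer–Villiger logic: formate 3 from aldehyde 2, the benzyl ether of o-vanillin 1. In 1 the two future catechol oxygens are already different (one is a phenol, the other still a formyl carbon), so no selective mono-alkylation of a catechol is needed.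

## Roads not taken

**Alternative 1:** The cut removes C4 as a separate one-carbon unit: C4a–C4 and C4–C3 are both broken and C4 is traced to carbon monoxide (A4).
- Forward key step: aryl iodide A2, A4 and the enolate of the α-methoxy ketone A3 are joined by Pd(dba)2, a zerovalent palladium source, with 1,3-bis(diphenylphosphino)propane. Oxidative addition, CO insertion and acylation of the enolate by the aroylpalladium species give the 2-methoxy-1,3-diketone A1. Acidic removal of the methoxymethyl group and cyclodehydration would then close ring C.
- Merits: three components and two C–C bonds in one step; basic conditions that stress no acid-labile group; regiochemistry fixed by the position of iodine.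
- Weak points: the iodide is electron-rich and flanked by two ortho oxygens, so oxidative addition and enolate attack on a hindered aroylpalladium are slow, and CO-free arylation or reduction can compete. More seriously, ring A of A1 has oxygen at the future C5 and C7 but not at C8. After ring closure the 5-OMe must be cleaved selectively beside the 3-OMe (both sit next to the C4 carbonyl and chelate the same Lewis acid), and C8 must be hydroxylated by persulfate para to the 5-OH, a reaction that generally proceeds with modest efficiency.
- Comparison: this road reaches the carbon skeleton in fewer steps and is more convergent than the chosen plan. Against that the chosen plan has the C8 oxygen in place from o-vanillin, never needs a selective demethylation, and brings in the last oxygen through a quinone, not by persulfate C–H hydroxylation.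

**Alternative 2:** Three bonds of ring C are cut at once (C8a–O1, C4a–C4 and O1–C2), so that ring A becomes the aryne A6 and the remainder the acrylic acid A8.
- Forward key step: CsF liberates A6 from the silyl triflate A7. The carboxylate of A8 adds through oxygen at the aryne carbon remote from the adjacent methoxy group, the aryl anion formed next to that methoxy group takes the acyl group intramolecularly, and the freed phenoxide displaces the β-methoxy group by addition–elimination to give flavone A5.
- Merits: a flavone in one operation from two fragments, no transition metal, and dependable regiochemistry of addition to a 3-alkoxyaryne.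
- Weak points: the aryl anion can be protonated by the acid before the acyl shift through a four-membered transition state, which leaves a simple aryl ester. A7 takes several steps. A5 again has the 5,7-pattern without O8, so the same selective 5-demethylation and persulfate hydroxylation follow as in alternative 1. An aryne that already carried the C8 oxygen would send the carboxylate to the wrong terminus, because nucleophiles add at the carbon remote from an adjacent alkoxy group.
- Comparison: in step count to a flavone this is the shortest road of all. The chosen plan is longer but has the correct ring A oxygenation from the outset and no methyl ether cleavage.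

**Alternative 3:** The cut is at C3–C4 and C2=C3, with C3 and its methoxy group traced to the ylide A11.
- Forward key step: acid chloride A10, made from acid A12 by double aroylation and chlorination, C-acylates A11. A second equivalent of A11 deprotonates the phosphonium salt. On heating in toluene the acyl ylide olefinates the carbonyl of the neighbouring aryl ester with loss of the phosphorus as its oxide, closing ring C to give A9. Hydrolysis of the 8-O-aroyl group would lead to phenol 14 of the chosen route.
- Merits: the 7-OMe/8-O pattern is correct from the start, the 3-OMe arrives with C3, the aroyl group doubles as the O8 protecting group, and 14 would be reached in roughly half the steps.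
- Weak points: the non-stabilised, strongly basic α-methoxy ylide must choose the acid chloride over two activated aryl esters in the same molecule, and attack there would scramble the acyl groups. The ester carbonyl to be olefinated belongs to the hindered, electron-rich ring B acid and is a poor Wittig acceptor. One equivalent of ring B is thrown away. A12 is far less accessible than o-vanillin.
- Comparison: this road is shorter, and that has to be conceded. The chosen plan offers in return a unique reactive site at every bond-forming step, single use of ring B, and a ring closure at an arene carbon activated by a para methoxy group in place of an olefination of a deactivated ester.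

Key step: step 7

Remarks on the chemistry:
- 2,3,4-Trimethoxybenzoic acid, activated as its chloride, is used as the ring B source because acylation of a preformed ester enolate by an acid chloride is more dependable than a crossed condensation of two methyl esters.
- Compounds 9–12 are written as the 2E isomers expected from chelation-controlled triflation and stereoretentive coupling. The key step does not depend on isomeric purity, because the acylium ion can rotate about its C2–C3 bond.
- SnCl4 in step 7 acts as a Lewis acid promoter and is not consumed in the balanced equation.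

## Route

Step 1
Reactants: 1 2-hydroxy-3-methoxybenzaldehyde (o-vanillin)
Product: 2 2-(benzyloxy)-3-methoxybenzaldehyde
Conditions: BnBr, K2CO3, DMF, 60 °C
Reagents that add atoms: benzyl bromide, BrCc1ccccc1
Why: Williamson etherification of the phenol; carbonate in DMF breaks the hydrogen bond to the aldehyde and the phenoxide is benzylated cleanly.

Step 2
Reactants: 2 2-(benzyloxy)-3-methoxybenzaldehyde
Product: 4 2-(benzyloxy)-3-methoxyphenol, via aryl formate 3 (not isolated)
Conditions: mCPBA, CH2Cl2, 0 °C → rt; aq. NaHCO3 wash; then K2CO3 (cat.), MeOH, rt
Reagents that add atoms: mCPBA (3-chloroperoxybenzoic acid), OOC(=O)c1cccc(Cl)c1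
Why: Baeyer–Villiger (Dakin-type) oxidation; the electron-rich aryl group with an ortho alkoxy donor migrates in preference to hydride to give the formate, which is methanolysed under mild carbonate catalysis without touching the benzyl ether.

Step 3
Reactants: 5 2,3,4-trimethoxybenzoic acid; 6 methyl methoxyacetate
Product: 8 racemic methyl 2-methoxy-3-oxo-3-(2,3,4-trimethoxyphenyl)propanoate, via aroyl chloride 7 (not isolated)
Conditions: 5, (COCl)2, cat. DMF, CH2Cl2, 0 °C → rt, concentrate; 6 (2.2 equiv), LiN(SiMe3)2 (2.2 equiv), THF, −78 °C; then 7 in THF, −78 → −30 °C; aq. NH4Cl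
Reagents that add atoms: none
Why: C-acylation of a preformed lithium ester enolate by an aroyl chloride (crossed Claisen-type condensation); the second equivalent of enolate deprotonates the more acidic β-keto ester as it forms and so prevents a second acylation, and the new centre at C2 is racemic and is erased in step 4.

Step 4
Reactants: 8 racemic methyl 2-methoxy-3-oxo-3-(2,3,4-trimethoxyphenyl)propanoate
Product: 9 methyl (2E)-2-methoxy-3-(2,3,4-trimethoxyphenyl)-3-{[(trifluoromethyl)sulfonyl]oxy}prop-2-enoate
Conditions: NaH, Et2O, 0 °C; then Tf2O, −78 → 0 °C
Reagents that add atoms: trifluoromethanesulfonic anhydride, O=S(=O)(OS(=O)(=O)C(F)(F)F)C(F)(F)F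
Why: O-sulfonylation of a β-keto ester enolate; the sodium enolate sits in the six-membered chelate between the ketone oxygen and the ester carbonyl, so triflation should give the isomer with OTf cis to CO2Me (2E).

Step 5
Reactants: 9 methyl (2E)-2-methoxy-3-(2,3,4-trimethoxyphenyl)-3-{[(trifluoromethyl)sulfonyl]oxy}prop-2-enoate; 4 2-(benzyloxy)-3-methoxyphenol
Product: 10 methyl (2E)-3-[2-(benzyloxy)-3-methoxyphenoxy]-2-methoxy-3-(2,3,4-trimethoxyphenyl)prop-2-enoate
Conditions: Pd2(dba)3 (cat.), 2-di-tert-butylphosphino-2',4',6'-triisopropylbiphenyl (cat.), K3PO4, toluene, 90 °C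
Reagents that add atoms: none
Why: Palladium-catalysed C–O cross-coupling of an enol triflate with a phenol (Buchwald-type etherification): zerovalent palladium inserts into the activated vinyl C–OTf bond, phenoxide exchanges for triflate, and the bulky biaryl phosphine drives C–O reductive elimination with retention of alkene geometry; any uncatalysed addition–elimination of phenoxide at the same carbon gives the same product.

Step 6
Reactants: 10 methyl (2E)-3-[2-(benzyloxy)-3-methoxyphenoxy]-2-methoxy-3-(2,3,4-trimethoxyphenyl)prop-2-enoate
Product: 11 (2E)-3-[2-(benzyloxy)-3-methoxyphenoxy]-2-methoxy-3-(2,3,4-trimethoxyphenyl)prop-2-enoic acid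
Conditions: LiOH, THF/MeOH/H2O, 50 °C; then aq. HCl to pH 3
Reagents that add atoms: lithium hydroxide, [Li+].[OH-]
Why: Saponification of the methyl ester; the α-methoxy group lowers the electrophilicity of C3 of the push-pull alkene, so hydroxide should attack the acyl carbon and leave the aryl vinyl ether in place.

Step 7
Reactants: 11 (2E)-3-[2-(benzyloxy)-3-methoxyphenoxy]-2-methoxy-3-(2,3,4-trimethoxyphenyl)prop-2-enoic acid
Product: 13 8-(benzyloxy)-3,7-dimethoxy-2-(2,3,4-trimethoxyphenyl)-4H-chromen-4-one, via acyl chloride 12 (not isolated)
Conditions: (COCl)2, cat. DMF, CH2Cl2, 0 °C → rt, concentrate; then SnCl4, CH2Cl2, −40 → 0 °C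
Reagents that add atoms: none
Why: Oxalyl chloride with catalytic DMF converts acid 11 into acyl chloride 12, from which SnCl4 abstracts chloride to give an acylium ion stabilised by the β-aryloxy and α-methoxy donors (a ketenyl oxocarbenium resonance form). The cation attacks the phenoxy ring at the carbon ortho to the ether oxygen, and loss of a proton from the arenium ion gives the chromone. The closest known reaction is the Ruhemann flavone synthesis, the acid-mediated cyclisation of β-aryloxycinnamic acids, which is an intramolecular Friedel–Crafts acylation. Ring C closes in a six-membered mode, 6-exo-dig at the acylium carbon, forming C4–C4a, and no stereocentre is created. Within ring A the site is fixed by the substrate: of the two positions ortho to the ether oxygen one carries the benzyloxy group, so only C4a is open, and it is para to the 7-OMe. Closure onto C6' of ring B is disfavoured because the E geometry holds the acyl group cis to the aryloxy group, because it would form a strained five-membered indenone, and because the 3'-OMe para to C6' is flanked by two methoxy groups and conjugates poorly. Any Z isomer can still react, since the C2–C3 bond of the acylium ion has single-bond character in its oxocarbenium form and rotates into the reactive geometry. The mild Lewis acid and low temperature are chosen so that the benzyl ether survives.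

Step 8
Reactants: 13 8-(benzyloxy)-3,7-dimethoxy-2-(2,3,4-trimethoxyphenyl)-4H-chromen-4-one
Product: 14 8-hydroxy-3,7-dimethoxy-2-(2,3,4-trimethoxyphenyl)-4H-chromen-4-one
Conditions: H2 (1 atm), Pd/C, EtOAc/MeOH, rt
Reagents that add atoms: none
Why: Hydrogenolysis of an aryl benzyl ether; the tetrasubstituted C2=C3 bond and the chromone carbonyl, both part of a vinylogous ester, are not reduced at balloon pressure and room temperature.

Step 9
Reactants: 14 8-hydroxy-3,7-dimethoxy-2-(2,3,4-trimethoxyphenyl)-4H-chromen-4-one
Product: 15 3,7-dimethoxy-2-(2,3,4-trimethoxyphenyl)-4H-chromene-4,5,8-trione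
Conditions: (KSO3)2NO (2.5 equiv), aq. KH2PO4, acetone/H2O, 0 °C → rt
Reagents that add atoms: potassium nitrosodisulfonate (Fremy's salt), [K+].[K+].[O-]S(=O)(=O)N([O])S(=O)(=O)[O-]
Why: Teuber oxidation: one Fremy radical abstracts the phenolic hydrogen, a second adds through oxygen at the free para carbon C5, and loss of imidodisulfonate gives the para-quinone; C7 (OMe) and C8a (ring fusion) block both ortho positions, so no ortho-quinone can form.

Step 10
Reactants: 15 3,7-dimethoxy-2-(2,3,4-trimethoxyphenyl)-4H-chromene-4,5,8-trione
Product: 16 5,8-dihydroxy-3,7-dimethoxy-2-(2,3,4-trimethoxyphenyl)-4H-chromen-4-one (5,8-dihydroxy-3,7,2',3',4'-pentamethoxyflavone)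
Conditions: Na2S2O4, EtOAc/H2O, rt, under argon
Reagents that add atoms: none
Why: Two-electron reduction of a quinone to its hydroquinone by dithionite; the product is stabilised by the hydrogen bond from 5-OH to the C4 carbonyl, and the neutral, oxygen-free work-up prevents re-oxidation.

## Compound list

1 | 2-hydroxy-3-methoxybenzaldehyde (o-vanillin) | COc1cccc(C=O)c1O | starting material
2 | 2-(benzyloxy)-3-methoxybenzaldehyde | COc1cccc(C=O)c1OCc1ccccc1 | intermediate
3 | 2-(benzyloxy)-3-methoxyphenyl formate | COc1cccc(OC=O)c1OCc1ccccc1 | intermediate (not isolated)
4 | 2-(benzyloxy)-3-methoxyphenol | COc1cccc(O)c1OCc1ccccc1 | intermediate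
5 | 2,3,4-trimethoxybenzoic acid | COc1ccc(C(=O)O)c(OC)c1OC | starting material
6 | methyl methoxyacetate | COCC(=O)OC | starting material
7 | 2,3,4-trimethoxybenzoyl chloride | COc1ccc(C(=O)Cl)c(OC)c1OC | intermediate (not isolated)
8 | methyl 2-methoxy-3-oxo-3-(2,3,4-trimethoxyphenyl)propanoate (racemic) | COC(=O)C(OC)C(=O)c1ccc(OC)c(OC)c1OC | intermediate
9 | methyl (2E)-2-methoxy-3-(2,3,4-trimethoxyphenyl)-3-{[(trifluoromethyl)sulfonyl]oxy}prop-2-enoate | COC(=O)/C(OC)=C(\OS(=O)(=O)C(F)(F)F)c1ccc(OC)c(OC)c1OC | intermediate
10 | methyl (2E)-3-[2-(benzyloxy)-3-methoxyphenoxy]-2-methoxy-3-(2,3,4-trimethoxyphenyl)prop-2-enoate | COC(=O)/C(OC)=C(\Oc1cccc(OC)c1OCc1ccccc1)c1ccc(OC)c(OC)c1OC | intermediate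
11 | (2E)-3-[2-(benzyloxy)-3-methoxyphenoxy]-2-methoxy-3-(2,3,4-trimethoxyphenyl)prop-2-enoic acid | OC(=O)/C(OC)=C(\Oc1cccc(OC)c1OCc1ccccc1)c1ccc(OC)c(OC)c1OC | intermediate
12 | (2E)-3-[2-(benzyloxy)-3-methoxyphenoxy]-2-methoxy-3-(2,3,4-trimethoxyphenyl)prop-2-enoyl chloride | ClC(=O)/C(OC)=C(\Oc1cccc(OC)c1OCc1ccccc1)c1ccc(OC)c(OC)c1OC | intermediate (not isolated)
13 | 8-(benzyloxy)-3,7-dimethoxy-2-(2,3,4-trimethoxyphenyl)-4H-chromen-4-one | COc1ccc2c(c1OCc1ccccc1)oc(-c1ccc(OC)c(OC)c1OC)c(OC)c2=O | intermediate
14 | 8-hydroxy-3,7-dimethoxy-2-(2,3,4-trimethoxyphenyl)-4H-chromen-4-one | COc1ccc2c(c1O)oc(-c1ccc(OC)c(OC)c1OC)c(OC)c2=O | intermediate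
15 | 3,7-dimethoxy-2-(2,3,4-trimethoxyphenyl)-4H-chromene-4,5,8-trione | COC1=CC(=O)C2=C(C1=O)OC(c1ccc(OC)c(OC)c1OC)=C(OC)C2=O | intermediate
16 | 5,8-dihydroxy-3,7-dimethoxy-2-(2,3,4-trimethoxyphenyl)-4H-chromen-4-one | COc1ccc(-c2oc3c(O)c(OC)cc(O)c3c(=O)c2OC)c(OC)c1OC | target

## Step count and risks

Total step count: 10 steps.
Longest linear sequence: 8 steps (steps 1, 2, 5, 6, 7, 8, 9, 10; the ring B branch through steps 3 and 4 is equally long).

**Step 7 (key step).** The benzyl group may be lost to the Lewis acid before ring closure, or the donor-stabilised acylium ion may be too weak an electrophile, so that cleavage of the aryl vinyl ether overtakes acylation. Loss of benzyl after closure is harmless, since it leads to 14. The fallback forms C4–C4a by aryllithium acylation and closes ring C at O1–C2. It sets out from phenol 4 and returns at 13.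
- Phenol 4 is protected (MOMCl, i-Pr2NEt) as 2-(benzyloxy)-1-methoxy-3-(methoxymethoxy)benzene F1.
- Directed ortho-lithiation (n-BuLi, TMEDA, THF, −20 °C) at the only position ortho to the methoxymethoxy group and quenching with N,2-dimethoxy-N-methylacetamide gives 1-[3-(benzyloxy)-4-methoxy-2-(methoxymethoxy)phenyl]-2-methoxyethan-1-one F2.
- HCl in MeOH frees 1-[3-(benzyloxy)-2-hydroxy-4-methoxyphenyl]-2-methoxyethan-1-one F3.
- Its dianion (LiN(SiMe3)2, THF, −78 °C) is C-aroylated by chloride 7 in a one-pot Baker–Venkataraman-type process to give racemic 1-[3-(benzyloxy)-2-hydroxy-4-methoxyphenyl]-2-methoxy-3-(2,3,4-trimethoxyphenyl)propane-1,3-dione F4.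
- Cyclodehydration (TsOH, toluene, 80 °C) gives 13.

**Step 5.** The phenoxide may attack the sulfur of the triflate and transfer the triflyl group, returning the enolate of 8. Reductive elimination at the crowded tetrasubstituted vinylpalladium may also be slow. The fallback removes the sulfonyl group from the problem. It sets out from 8 and returns at 10.
- Vilsmeier-type chlorination of 8 ((COCl)2, DMF, CH2Cl2) gives methyl (2E)-3-chloro-2-methoxy-3-(2,3,4-trimethoxyphenyl)prop-2-enoate F5.
- Classical thermal addition–elimination of the phenoxide of 4 (Cs2CO3, DMF, 70 °C) gives 10.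
- Because the enolate adduct rotates freely, 10 may be accompanied by methyl (2Z)-3-[2-(benzyloxy)-3-methoxyphenoxy]-2-methoxy-3-(2,3,4-trimethoxyphenyl)prop-2-enoate F6. Both isomers can be carried on, since the acylium ion of step 7 equilibrates the geometry.

**Step 3.** O-acylation or a second acylation of the enolate, or self-condensation of the methoxyacetate enolate on warming, may erode the C-acylation. The fallback brings in the methoxy group by carbene O–H insertion. It sets out from chloride 7 and returns at 8.
- Chloride 7 with potassium methyl malonate, MgCl2 and Et3N in MeCN gives, after decarboxylation, methyl 3-oxo-3-(2,3,4-trimethoxyphenyl)propanoate F7.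
- Diazo transfer (4-acetamidobenzenesulfonyl azide, Et3N) gives methyl 2-diazo-3-oxo-3-(2,3,4-trimethoxyphenyl)propanoate F8.
- Dirhodium tetraacetate Rh2(OAc)4 in MeOH/CH2Cl2 inserts the carbene into the O–H bond of methanol to give 8.

**Step 9.** The methoxyquinone is a vinylogous ester and may be attacked by water or excess oxidant (hydrolysis of the 7-OMe, over-oxidation), and hydrogen abstraction from the phenol may be slow. The fallback is an ionic para-hydroxylation that bypasses 15. It sets out from 14 and returns at 16.
- Elbs persulfate oxidation (K2S2O8, aq. NaOH/pyridine, 0 °C → rt) gives potassium 8-hydroxy-3,7-dimethoxy-4-oxo-2-(2,3,4-trimethoxyphenyl)-4H-chromen-5-yl sulfate F9.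
- Hydrolysis in warm aq. HCl gives 16 directly.

**Step 6.** Hydroxide may add at C3 and expel the aryloxide, or hydrolysis of the crowded ester may be slow. The fallback cleaves the ester at the methyl carbon instead of the acyl carbon: SN2 demethylation with LiI in pyridine at reflux, from 10 to 11, with no new compound.

## Further compounds

F1 | step 7 | 2-(benzyloxy)-1-methoxy-3-(methoxymethoxy)benzene | COCOc1cccc(OC)c1OCc1ccccc1
F2 | step 7 | 1-[3-(benzyloxy)-4-methoxy-2-(methoxymethoxy)phenyl]-2-methoxyethan-1-one | COCC(=O)c1ccc(OC)c(OCc2ccccc2)c1OCOC
F3 | step 7 | 1-[3-(benzyloxy)-2-hydroxy-4-methoxyphenyl]-2-methoxyethan-1-one | COCC(=O)c1ccc(OC)c(OCc2ccccc2)c1O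
F4 | step 7 | 1-[3-(benzyloxy)-2-hydroxy-4-methoxyphenyl]-2-methoxy-3-(2,3,4-trimethoxyphenyl)propane-1,3-dione (racemic) | COc1ccc(C(=O)C(OC)C(=O)c2ccc(OC)c(OCc3ccccc3)c2O)c(OC)c1OC
F5 | step 5 | methyl (2E)-3-chloro-2-methoxy-3-(2,3,4-trimethoxyphenyl)prop-2-enoate | COC(=O)/C(OC)=C(\Cl)c1ccc(OC)c(OC)c1OC
F6 | step 5 | methyl (2Z)-3-[2-(benzyloxy)-3-methoxyphenoxy]-2-methoxy-3-(2,3,4-trimethoxyphenyl)prop-2-enoate | COC(=O)/C(OC)=C(/Oc1cccc(OC)c1OCc1ccccc1)c1ccc(OC)c(OC)c1OC
F7 | step 3 | methyl 3-oxo-3-(2,3,4-trimethoxyphenyl)propanoate | COC(=O)CC(=O)c1ccc(OC)c(OC)c1OC
F8 | step 3 | methyl 2-diazo-3-oxo-3-(2,3,4-trimethoxyphenyl)propanoate | COC(=O)C(=[N+]=[N-])C(=O)c1ccc(OC)c(OC)c1OC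
F9 | step 9 | potassium 8-hydroxy-3,7-dimethoxy-4-oxo-2-(2,3,4-trimethoxyphenyl)-4H-chromen-5-yl sulfate | COc1cc(OS(=O)(=O)[O-])c2c(c1O)oc(-c1ccc(OC)c(OC)c1OC)c(OC)c2=O.[K+]
F0 | step 6 | none | none
A1 | alternative 1 | 1-[2,4-dimethoxy-6-(methoxymethoxy)phenyl]-2-methoxy-3-(2,3,4-trimethoxyphenyl)propane-1,3-dione (racemic) | COCOc1cc(OC)cc(OC)c1C(=O)C(OC)C(=O)c1ccc(OC)c(OC)c1OC
A2 | alternative 1 | 2-iodo-1,5-dimethoxy-3-(methoxymethoxy)benzene | COCOc1cc(OC)cc(OC)c1I
A3 | alternative 1 | 2-methoxy-1-(2,3,4-trimethoxyphenyl)ethan-1-one | COCC(=O)c1ccc(OC)c(OC)c1OC
A4 | alternative 1 | carbon monoxide | [C-]#[O+]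
A5 | alternative 2 | 3,5,7-trimethoxy-2-(2,3,4-trimethoxyphenyl)-4H-chromen-4-one | COc1cc(OC)c2c(c1)oc(-c1ccc(OC)c(OC)c1OC)c(OC)c2=O
A6 | alternative 2 | 3,5-dimethoxybenzyne (1,2-didehydro-3,5-dimethoxybenzene) | COC1=CC(OC)=CC#C1
A7 | alternative 2 | 3,5-dimethoxy-2-(trimethylsilyl)phenyl trifluoromethanesulfonate | COc1cc(OC)c([Si](C)(C)C)c(OS(=O)(=O)C(F)(F)F)c1
A8 | alternative 2 | (2Z)-2,3-dimethoxy-3-(2,3,4-trimethoxyphenyl)prop-2-enoic acid | OC(=O)/C(OC)=C(/OC)c1ccc(OC)c(OC)c1OC
A9 | alternative 3 | 3,7-dimethoxy-4-oxo-2-(2,3,4-trimethoxyphenyl)-4H-chromen-8-yl 2,3,4-trimethoxybenzoate | COc1ccc2c(c1OC(=O)c1ccc(OC)c(OC)c1OC)oc(-c1ccc(OC)c(OC)c1OC)c(OC)c2=O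
A10 | alternative 3 | 4-methoxy-2,3-bis[(2,3,4-trimethoxybenzoyl)oxy]benzoyl chloride | COc1ccc(C(=O)Cl)c(OC(=O)c2ccc(OC)c(OC)c2OC)c1OC(=O)c1ccc(OC)c(OC)c1OC
A11 | alternative 3 | (methoxymethylidene)triphenylphosphorane | COC=P(c1ccccc1)(c1ccccc1)c1ccccc1
A12 | alternative 3 | 2,3-dihydroxy-4-methoxybenzoic acid | COc1ccc(C(=O)O)c(O)c1O
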